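**Retrosynthetic overview**

1. Target 11 ← 10 by hydrogenolysis of ten benzyl ethers; 10 ← α,α-diaryl ketone 9 by reagent-controlled reduction, which sets the carbinol C2. (Chain carbons: C1 = diarylmethine, C2 = carbinol/carbonyl, C3 = CH2; flavan positions are written "flavan C2, C8" etc.)
2. Key disconnection: C1–flavan C8. C1 of a 1,3-diarylacetone is normally a nucleophilic enolate carbon; as the α-keto carbenoid from diazo ketone 7 it is an enolonium equivalent and is attacked by the nucleophilic flavan C8 of penta-O-benzylcatechin 3. A chiral proton shuttle sets C1.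
3. 7 ← ketone 6 ← reductive opening of flavan-3-one 4. Both 3 and 4 come from tetra-O-benzylcatechin 2, made from (+)-catechin 1.
4. Rings: none is built. The chroman of the lower half is carried through from 1; the pyran ring of the upper half is opened in step 4.

Assumption: in step 7 whichever enantiomer of the chiral phosphoric acid makes the (1S) epimer predominate is used.

**Route**

Step 1
Reactants: 1 (+)-catechin
Product: 2 (2R,3S)-5,7-bis(benzyloxy)-2-[3,4-bis(benzyloxy)phenyl]chroman-3-ol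
Conditions: BnBr (4.4 equiv), K2CO3, DMF, 0 °C to rt, argon
Reagents that add atoms: benzyl bromide, BrCc1ccccc1
Why: Williamson etherification of the four phenols only; carbonate does not deprotonate the secondary alcohol, and the two flavan stereocentres are untouched.

Step 2
Reactants: 2 (2R,3S)-5,7-bis(benzyloxy)-2-[3,4-bis(benzyloxy)phenyl]chroman-3-ol
Product: 3 (2R,3S)-3,5,7-tris(benzyloxy)-2-[3,4-bis(benzyloxy)phenyl]chromane
Conditions: NaH, BnBr, DMF, 0 °C to rt
Reagents that add atoms: benzyl bromide, BrCc1ccccc1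
Why: Williamson etherification of the 3-OH, so that no O–H bond is left to intercept the carbenoid of step 7; it is removed with the other benzyl groups at the end.

Step 3
Reactants: 2 (2R,3S)-5,7-bis(benzyloxy)-2-[3,4-bis(benzyloxy)phenyl]chroman-3-ol
Product: 4 (2R)-5,7-bis(benzyloxy)-2-[3,4-bis(benzyloxy)phenyl]chroman-3-one
Conditions: Dess–Martin periodinane, CH2Cl2, rt
Reagents that add atoms: none
Why: Dess–Martin oxidation of the secondary alcohol to the flavan-3-one, which turns the flavan C2–O1 bond into a cleavable α-aryloxy ketone bond.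

Step 4
Reactants: 4 (2R)-5,7-bis(benzyloxy)-2-[3,4-bis(benzyloxy)phenyl]chroman-3-one
Product: 5 1-[3,4-bis(benzyloxy)phenyl]-3-[2,4-bis(benzyloxy)-6-hydroxyphenyl]propan-2-one
Conditions: SmI2 (2.5 equiv), THF–MeOH, −78 °C; pH 7 buffer work-up
Reagents that add atoms: none
Why: SmI2 reductive cleavage of an α-aryloxy ketone: ketyl formation expels the phenoxide, methanol protonates the enolate, and the open 1,3-diarylacetone results with the old stereocentre erased.

Step 5
Reactants: 5 1-[3,4-bis(benzyloxy)phenyl]-3-[2,4-bis(benzyloxy)-6-hydroxyphenyl]propan-2-one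
Product: 6 1-[3,4-bis(benzyloxy)phenyl]-3-[2,4,6-tris(benzyloxy)phenyl]propan-2-one
Conditions: BnBr (1.1 equiv), K2CO3, acetone, rt
Reagents that add atoms: benzyl bromide, BrCc1ccccc1
Why: Williamson etherification; only the phenol is deprotonated by carbonate at rt, and capping it stops it from re-closing onto C1 in step 7.

Step 6
Reactants: 6 1-[3,4-bis(benzyloxy)phenyl]-3-[2,4,6-tris(benzyloxy)phenyl]propan-2-one
Product: 7 1-diazo-1-[3,4-bis(benzyloxy)phenyl]-3-[2,4,6-tris(benzyloxy)phenyl]propan-2-one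
Conditions: p-ABSA (1.2 equiv), DBU (1.5 equiv), MeCN, 0 °C to rt
Reagents that add atoms: 4-acetamidobenzenesulfonyl azide, CC(=O)Nc1ccc(cc1)S(=O)(=O)N=[N+]=[N-]
Why: Regitz diazo transfer; DBU enolises the less hindered, more acidic catechol-side CH2 (the other CH2 carries a ring twisted by two ortho benzyloxy groups), so the diazo group is placed at C1.

Step 7
Reactants: 7 1-diazo-1-[3,4-bis(benzyloxy)phenyl]-3-[2,4,6-tris(benzyloxy)phenyl]propan-2-one; 3 (2R,3S)-3,5,7-tris(benzyloxy)-2-[3,4-bis(benzyloxy)phenyl]chromane (1.5 equiv)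
Product: 9 (1S)-1-[3,4-bis(benzyloxy)phenyl]-1-[(2R,3S)-3,5,7-tris(benzyloxy)-2-(3,4-bis(benzyloxy)phenyl)chroman-8-yl]-3-[2,4,6-tris(benzyloxy)phenyl]propan-2-one, via enol tautomer 8 (not isolated)
Conditions: Rh2(OAc)4 (1 mol %), 3,3′-bis(2,4,6-triisopropylphenyl)-1,1′-binaphthyl-2,2′-diyl hydrogen phosphate (5 mol %, the enantiomer that furnishes the (1S) ketone), CH2Cl2, 4 Å MS, 0 °C, slow addition of 7 over 3 h
Reagents that add atoms: none
Why: Proposed new method: loss of N2 at dirhodium makes C1 an electrophilic α-keto carbene carbon (enolonium equivalent), which the most nucleophilic and less hindered flavan C8 of 3 attacks (same site preference as NBS bromination of 5,7-di-O-benzylflavans); rearomatisation releases enol 8, which the chiral phosphoric acid protonates at C1 as a proton shuttle to set (1S); the closest known reaction type is dirhodium-carbene aryl C–H functionalisation of trialkoxybenzenes and dialkylanilines by aryldiazoacetates and α-aryl-α-diazoketones with phosphoric-acid control of the new stereocentre, and excess 3 with slow addition is meant to outrun oxonium-ylide formation and benzylic C–H insertion.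

Step 8
Reactants: 9 (1S)-1-[3,4-bis(benzyloxy)phenyl]-1-[(2R,3S)-3,5,7-tris(benzyloxy)-2-(3,4-bis(benzyloxy)phenyl)chroman-8-yl]-3-[2,4,6-tris(benzyloxy)phenyl]propan-2-one
Product: 10 (1S,2S)-1-[3,4-bis(benzyloxy)phenyl]-1-[(2R,3S)-3,5,7-tris(benzyloxy)-2-(3,4-bis(benzyloxy)phenyl)chroman-8-yl]-3-[2,4,6-tris(benzyloxy)phenyl]propan-2-ol
Conditions: (R)-2-methyl-CBS-oxazaborolidine (0.5 equiv), BH3·SMe2 (1.0 equiv), toluene, −30 °C; MeOH quench
Reagents that add atoms: none
Why: Corey–Bakshi–Shibata reduction: with the branched diarylmethyl group as the large and the benzylic CH2 as the small ketone substituent, the (R)-catalyst delivers hydride to the face that gives (2S), and the cold, base-free medium does not enolise the labile C1.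

Step 9
Reactants: 10 (1S,2S)-1-[3,4-bis(benzyloxy)phenyl]-1-[(2R,3S)-3,5,7-tris(benzyloxy)-2-(3,4-bis(benzyloxy)phenyl)chroman-8-yl]-3-[2,4,6-tris(benzyloxy)phenyl]propan-2-ol
Product: 11 (1S,2S)-1-(3,4-dihydroxyphenyl)-1-[(2R,3S)-2-(3,4-dihydroxyphenyl)-3,5,7-trihydroxychroman-8-yl]-3-(2,4,6-trihydroxyphenyl)propan-2-ol
Conditions: H2 (1 atm), Pd(OH)2/C, THF–MeOH, rt; filtration under argon, Sephadex LH-20
Reagents that add atoms: none
Why: Hydrogenolysis of nine aryl benzyl ethers and one alkyl benzyl ether; the C–C bonds at the diarylmethine and the flavan pyran ring are inert under these mild conditions, so all four stereocentres survive.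

**Compound list**

1 | (+)-catechin, (2R,3S)-2-(3,4-dihydroxyphenyl)chromane-3,5,7-triol | Oc1cc(O)c2c(c1)O[C@H](c1ccc(O)c(O)c1)[C@@H](O)C2 | starting material
2 | (2R,3S)-5,7-bis(benzyloxy)-2-[3,4-bis(benzyloxy)phenyl]chroman-3-ol | c1ccccc1COc1cc(OCc3ccccc3)c2c(c1)O[C@H](c1ccc(OCc3ccccc3)c(OCc3ccccc3)c1)[C@@H](O)C2 | intermediate
3 | (2R,3S)-3,5,7-tris(benzyloxy)-2-[3,4-bis(benzyloxy)phenyl]chromane | c1ccccc1COc1cc(OCc3ccccc3)c2c(c1)O[C@H](c1ccc(OCc3ccccc3)c(OCc3ccccc3)c1)[C@@H](OCc1ccccc1)C2 | intermediate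
4 | (2R)-5,7-bis(benzyloxy)-2-[3,4-bis(benzyloxy)phenyl]chroman-3-one | c1ccccc1COc1cc(OCc3ccccc3)c2c(c1)O[C@H](c1ccc(OCc3ccccc3)c(OCc3ccccc3)c1)C(=O)C2 | intermediate
5 | 1-[3,4-bis(benzyloxy)phenyl]-3-[2,4-bis(benzyloxy)-6-hydroxyphenyl]propan-2-one | O=C(Cc1ccc(OCc2ccccc2)c(OCc2ccccc2)c1)Cc1c(O)cc(OCc2ccccc2)cc1OCc1ccccc1 | intermediate
6 | 1-[3,4-bis(benzyloxy)phenyl]-3-[2,4,6-tris(benzyloxy)phenyl]propan-2-one | O=C(Cc1ccc(OCc2ccccc2)c(OCc2ccccc2)c1)Cc1c(OCc2ccccc2)cc(OCc2ccccc2)cc1OCc1ccccc1 | intermediate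
7 | 1-diazo-1-[3,4-bis(benzyloxy)phenyl]-3-[2,4,6-tris(benzyloxy)phenyl]propan-2-one | [N-]=[N+]=C(c1ccc(OCc2ccccc2)c(OCc2ccccc2)c1)C(=O)Cc1c(OCc2ccccc2)cc(OCc2ccccc2)cc1OCc1ccccc1 | intermediate
8 | enol tautomer of 9 (prop-1-en-2-ol; double-bond geometry not defined; not isolated) | OC(Cc1c(OCc2ccccc2)cc(OCc2ccccc2)cc1OCc1ccccc1)=C(c1ccc(OCc2ccccc2)c(OCc2ccccc2)c1)c1c(OCc2ccccc2)cc(OCc2ccccc2)c2c1O[C@H](c1ccc(OCc3ccccc3)c(OCc3ccccc3)c1)[C@@H](OCc1ccccc1)C2 | intermediate
9 | (1S)-1-[3,4-bis(benzyloxy)phenyl]-1-[(2R,3S)-3,5,7-tris(benzyloxy)-2-(3,4-bis(benzyloxy)phenyl)chroman-8-yl]-3-[2,4,6-tris(benzyloxy)phenyl]propan-2-one | c1ccccc1COc1cc(OCc2ccccc2)c(CC(=O)[C@@H](c2ccc(OCc4ccccc4)c(OCc4ccccc4)c2)c2c(OCc4ccccc4)cc(OCc4ccccc4)c3c2O[C@H](c2ccc(OCc4ccccc4)c(OCc4ccccc4)c2)[C@@H](OCc2ccccc2)C3)c(OCc2ccccc2)c1 | intermediate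
10 | (1S,2S)-1-[3,4-bis(benzyloxy)phenyl]-1-[(2R,3S)-3,5,7-tris(benzyloxy)-2-(3,4-bis(benzyloxy)phenyl)chroman-8-yl]-3-[2,4,6-tris(benzyloxy)phenyl]propan-2-ol | c1ccccc1COc1cc(OCc2ccccc2)c(C[C@H](O)[C@@H](c2ccc(OCc4ccccc4)c(OCc4ccccc4)c2)c2c(OCc4ccccc4)cc(OCc4ccccc4)c3c2O[C@H](c2ccc(OCc4ccccc4)c(OCc4ccccc4)c2)[C@@H](OCc2ccccc2)C3)c(OCc2ccccc2)c1 | intermediate
11 | CNP0175733.2, (1S,2S)-1-(3,4-dihydroxyphenyl)-1-[(2R,3S)-2-(3,4-dihydroxyphenyl)-3,5,7-trihydroxychroman-8-yl]-3-(2,4,6-trihydroxyphenyl)propan-2-ol | Oc1cc(O)c(C[C@H](O)[C@@H](c2ccc(O)c(O)c2)c2c(O)cc(O)c3c2O[C@H](c2ccc(O)c(O)c2)[C@@H](O)C3)c(O)c1 | target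

**Step count**

Total: 9 steps. Longest linear sequence: 8 steps (1, 3, 4, 5, 6, 7, 8, 9); step 2 is the one-step branch to the nucleophile 3.

**Steps most likely to fail, with fallbacks**

Step 7 (key C–C bond). The carbenoid may be diverted by the ortho benzyloxy oxygens of its own phloroglucinol ring (oxonium ylide) or by benzylic C–H insertion, and control of C1 by the acid is unproven on this substrate. The fallback generates the electrophilic α-carbon without a carbene. It sets out from 6, which is converted with TMSOTf and Et3N (CH2Cl2, 0 °C) into the aryl-conjugated (Z)-1-[3,4-bis(benzyloxy)phenyl]-2-(trimethylsilyloxy)-3-[2,4,6-tris(benzyloxy)phenyl]prop-1-ene F1. F1 is oxidised with [hydroxy(tosyloxy)iodo]benzene and BF3·OEt2 at −78 °C, and 3 is then added, which attacks through flavan C8. This gives the coupled ketone as both C1 epimers, 9 and the (1R) epimer of 9 F2. They are separated, F2 is re-equilibrated at C1 with DBU in toluene and recycled, and the route is rejoined at 9.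

Step 8 (C2 by reagent control). A Felkin–Anh reading of the α,α-diaryl centre puts hydride anti to the 2,6-dioxygenated flavanyl ring, which favours the (2R) epimer from (1S)-9. The catalyst therefore has to override the substrate, and the diastereomer ratio may be modest. The fallback gives up reagent control for a separation and recycle loop. It sets out from 9: NaBH4 in THF–MeOH at −78 °C gives 10 together with the (1S,2R) epimer of 10 F3. 10 is isolated, which is the return to the route at 10, and F3 is oxidised back to 9 with Dess–Martin periodinane and resubmitted.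

Step 6 (site of diazo transfer). Both α-positions of 6 are benzylic, so some diazo transfer at the phloroglucinol-side CH2 is possible. The fallback moves the diazo transfer before the last benzylation so that charge, not sterics, directs it. It sets out from 5: with p-ABSA and excess DBU the phenol is deprotonated, the phenoxide ring deactivates its own CH2, and only the catechol-side CH2 reacts, giving 1-diazo-1-[3,4-bis(benzyloxy)phenyl]-3-[2,4-bis(benzyloxy)-6-hydroxyphenyl]propan-2-one F4. Benzylation of F4 (BnBr, K2CO3, acetone) returns to the route at 7.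

**Further compounds**

F1 | step 7 | (Z)-1-[3,4-bis(benzyloxy)phenyl]-2-(trimethylsilyloxy)-3-[2,4,6-tris(benzyloxy)phenyl]prop-1-ene | C[Si](C)(C)O/C(=C\c1ccc(OCc2ccccc2)c(OCc2ccccc2)c1)Cc1c(OCc2ccccc2)cc(OCc2ccccc2)cc1OCc1ccccc1
F2 | step 7 | (1R) epimer of 9 | c1ccccc1COc1cc(OCc2ccccc2)c(CC(=O)[C@H](c2ccc(OCc4ccccc4)c(OCc4ccccc4)c2)c2c(OCc4ccccc4)cc(OCc4ccccc4)c3c2O[C@H](c2ccc(OCc4ccccc4)c(OCc4ccccc4)c2)[C@@H](OCc2ccccc2)C3)c(OCc2ccccc2)c1
F3 | step 8 | (1S,2R) epimer of 10 | c1ccccc1COc1cc(OCc2ccccc2)c(C[C@@H](O)[C@@H](c2ccc(OCc4ccccc4)c(OCc4ccccc4)c2)c2c(OCc4ccccc4)cc(OCc4ccccc4)c3c2O[C@H](c2ccc(OCc4ccccc4)c(OCc4ccccc4)c2)[C@@H](OCc2ccccc2)C3)c(OCc2ccccc2)c1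
F4 | step 6 | 1-diazo-1-[3,4-bis(benzyloxy)phenyl]-3-[2,4-bis(benzyloxy)-6-hydroxyphenyl]propan-2-one | [N-]=[N+]=C(c1ccc(OCc2ccccc2)c(OCc2ccccc2)c1)C(=O)Cc1c(O)cc(OCc2ccccc2)cc1OCc1ccccc1
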